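**Retrosynthetic overview**
1. The oxepane is closed last, by 7-endo opening of an L-malic-acid-derived epoxide by the cyclohexanol oxygen of 36.
2. The cyclohexane core is (R)-linalool-derived enone 23: alkoxide-directed conjugate addition of Grignard 30 makes the linker bond, and enolate alkylation with epoxy iodide 29 makes the quaternary carbon.
3. Key step: Johnson–Claisen [3,3] rearrangement of allylic alcohol 14 forms the ring-to-side-chain C–C bond, sets that stereocentre and places the trisubstituted alkene.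
4. The hydroazulene comes from (S)-limonene: aldol cyclopentene 4, then a hydrogen-atom-transfer 7-endo radical cyclization (7 to 8), then epoxidation/isomerization and hydroxyl-directed hydrogenation for the cis ring fusion and carbinol.
5. Ring order: cyclopentene, cycloheptanone, (Claisen), cyclohexenone (ring-closing metathesis), oxepane.

Assumption: the target is the single stereoisomer written in the SMILES; hydroazulene locants follow azulene numbering (C1 carbinol, C4 CMe2, C5 side-chain carbon, C6 ring-methyl carbon), and Az(OTES) means the (1S,3aS,5R,8aS)-1,4,4,6-tetramethyl-1-(triethylsilyloxy)-1,2,3,3a,4,5,8,8a-octahydroazulen-5-yl group.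

**Hydroazulene half**

Step 1
Reactants: 1 (S)-(−)-limonene
Product: 3 (3S)-6-oxo-3-(prop-1-en-2-yl)heptanal, via limonene 1,2-oxide 2 (not isolated)
Conditions: mCPBA, CH2Cl2, 0 °C; then H5IO6, THF/H2O, 23 °C
Reagents that add atoms: mCPBA (O=C(OO)c1cccc(Cl)c1); water (O)
Why: The electron-rich trisubstituted ring alkene is epoxidized selectively (Prilezhaev) and the epoxide is hydrolysed and cleaved by periodic acid (glycol cleavage), leaving the bought stereocentre untouched.

Step 2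
Reactants: 3 (3S)-6-oxo-3-(prop-1-en-2-yl)heptanal
Product: 4 (5R)-2-methyl-5-(prop-1-en-2-yl)cyclopent-1-ene-1-carbaldehyde
Conditions: piperidine (cat.), AcOH (cat.), Et2O, 35 °C
Reagents that add atoms: none
Why: Intramolecular aldol condensation (the aldehyde enamine adds to the methyl ketone, then dehydration) closes the five-membered ring; no stereocentre is formed or touched.

Step 3
Reactants: 4 (5R)-2-methyl-5-(prop-1-en-2-yl)cyclopent-1-ene-1-carbaldehyde
Product: 5 [(5R)-2-methyl-5-(prop-1-en-2-yl)cyclopent-1-en-1-yl]methanol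
Conditions: NaBH4, CeCl3·7H2O, MeOH, 0 °C
Reagents that add atoms: none
Why: Luche reduction gives clean 1,2-reduction of the enal.

Step 4
Reactants: 5 [(5R)-2-methyl-5-(prop-1-en-2-yl)cyclopent-1-en-1-yl]methanol
Product: 6 (5R)-1-(bromomethyl)-2-methyl-5-(prop-1-en-2-yl)cyclopent-1-ene
Conditions: PBr3, Et2O, 0 °C
Reagents that add atoms: phosphorus tribromide (BrP(Br)Br)
Why: Bromination of the primary allylic alcohol; the primary bromide is also the thermodynamic allylic isomer.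

Step 5
Reactants: 6 (5R)-1-(bromomethyl)-2-methyl-5-(prop-1-en-2-yl)cyclopent-1-ene
Product: 7 3-methyl-1-[(5R)-2-methyl-5-(prop-1-en-2-yl)cyclopent-1-en-1-yl]but-3-en-2-one
Conditions: CO (3 atm), tributyl(prop-1-en-2-yl)stannane, Pd2(dba)3 (2.5 mol %), AsPh3, THF, 50 °C
Reagents that add atoms: carbon monoxide ([C-]#[O+]); tributyl(prop-1-en-2-yl)stannane (CCCC[Sn](CCCC)(CCCC)C(C)=C)
Why: Carbonylative Stille coupling acylates the less hindered allyl terminus under neutral conditions, so the β,γ-alkene stays in place.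

Step 6
Reactants: 7 3-methyl-1-[(5R)-2-methyl-5-(prop-1-en-2-yl)cyclopent-1-en-1-yl]but-3-en-2-one
Product: 8 (3aR)-1,4,4,6-tetramethyl-2,3,3a,4,5,6,7,8-octahydroazulen-7-one (C1=C8a alkene; C6 epimers)
Conditions: Fe(acac)3, PhSiH3, EtOH/(CH2OH)2, 60 °C, 0.01 M
Reagents that add atoms: none
Why: Hydrogen-atom transfer from an iron hydride to the isopropenyl CH2 gives the tertiary radical, which closes 7-endo onto the unsubstituted terminus of the isopropenyl ketone (intramolecular Giese addition), creating the gem-dimethyl quaternary carbon; the C6 epimers are erased in step 9.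

Step 7
Reactants: 8 (3aR)-1,4,4,6-tetramethyl-2,3,3a,4,5,6,7,8-octahydroazulen-7-one
Product: 10 (1S,3aR)-1-hydroxy-1,4,4,6-tetramethyl-1,2,3,3a,4,5,6,7-octahydroazulen-7-one (C8=C8a alkene; C6 epimers), via epoxy ketone 9 (not isolated)
Conditions: mCPBA, NaHCO3, CH2Cl2, 0 °C; then DBU, 23 °C
Reagents that add atoms: mCPBA (O=C(OO)c1cccc(Cl)c1)
Why: The tetrasubstituted alkene is epoxidized on the face of H-3a (the other face is blocked by the seven-membered ring and its gem-dimethyl group), and E1cB opening of the β,γ-epoxy ketone gives the γ-hydroxy enone, so the carbinol stereocentre is set by the limonene-derived centre.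

Step 8
Reactants: 10 (1S,3aR)-1-hydroxy-1,4,4,6-tetramethyl-1,2,3,3a,4,5,6,7-octahydroazulen-7-one
Product: 11 (1S,3aS,8aS)-1-hydroxy-1,4,4,6-tetramethyldecahydroazulen-7-one (cis-fused; OH and H-3a and H-8a all cis; C6 epimers)
Conditions: H2 (1 atm), [Ir(cod)(PCy3)(py)]PF6 (5 mol %), CH2Cl2, 23 °C
Reagents that add atoms: none
Why: Hydroxyl-directed homogeneous hydrogenation delivers hydrogen to C8a from the face of the tertiary alcohol, which gives the cis ring fusion.

Step 9
Reactants: 11 (1S,3aS,8aS)-1-hydroxy-1,4,4,6-tetramethyldecahydroazulen-7-one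
Product: 13 (1S,3aS,8aS)-1,4,4,6-tetramethyl-1-(triethylsilyloxy)-1,2,3,3a,4,7,8,8a-octahydroazulen-7-one (C5=C6 alkene), via bis(triethylsilyl) enol ether 12 (not isolated)
Conditions: TESOTf, Et3N, CH2Cl2, 0 → 23 °C; then Pd(OAc)2, MeCN, 23 °C
Reagents that add atoms: triethylsilyl trifluoromethanesulfonate (CC[Si](CC)(CC)OS(=O)(=O)C(F)(F)F)
Why: Equilibrating silylation gives the more substituted enol ether and protects the tertiary alcohol, and Saegusa–Ito dehydrogenation then gives the 2-methyl enone.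

Step 10
Reactants: 13 (1S,3aS,8aS)-1,4,4,6-tetramethyl-1-(triethylsilyloxy)-1,2,3,3a,4,7,8,8a-octahydroazulen-7-one
Product: 14 (1S,3aS,7R,8aS)-1,4,4,6-tetramethyl-1-(triethylsilyloxy)-1,2,3,3a,4,7,8,8a-octahydroazulen-7-ol (7-OH trans to H-8a)
Conditions: NaBH4, CeCl3·7H2O, MeOH, −78 → −40 °C
Reagents that add atoms: none
Why: Luche 1,2-reduction; hydride attacks the convex face of the cis-fused bicycle (the face of H-3a/H-8a; the concave face is screened by the cyclopentane and its C1 methyl), putting the hydroxyl on the concave face.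

Step 11
Reactants: 14 (1S,3aS,7R,8aS)-1,4,4,6-tetramethyl-1-(triethylsilyloxy)-1,2,3,3a,4,7,8,8a-octahydroazulen-7-ol
Product: 16 ethyl 2-[Az(OTES)]acetate, via ketene acetal 15 (not isolated)
Conditions: MeC(OEt)3, EtCO2H (cat.), 140 °C
Reagents that add atoms: triethyl orthoacetate (CCOC(C)(OCC)OCC)
Why: Johnson–Claisen [3,3]-sigmatropic rearrangement: the new C5–CH2 bond forms on the face that carried the C7–O bond (suprafacial 1,3-chirality transfer), which sets C5 as R and moves the alkene to C6=C7.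

Step 12
Reactants: 16 ethyl 2-[Az(OTES)]acetate
Product: 17 2-[Az(OTES)]ethanol
Conditions: LiAlH4, Et2O, 0 °C
Reagents that add atoms: none
Why: Hydride reduction of the ester to the primary alcohol.

Step 13
Reactants: 17 2-[Az(OTES)]ethanol
Product: 18 2-[Az(OTES)]ethyl iodide
Conditions: I2, PPh3, imidazole, CH2Cl2, 0 °C
Reagents that add atoms: iodine (II)
Why: Appel-type iodination of the primary alcohol.

**Cyclohexenone 23**

Step 14
Reactants: 19 (R)-(−)-linalool
Product: 21 (R)-5-ethenyl-5-methyloxolan-2-one, via lactol 20 (not isolated)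
Conditions: O3 (1.0 equiv), CH2Cl2/MeOH, −78 °C; Me2S; then PhI(OAc)2, TEMPO (cat.), CH2Cl2, 23 °C
Reagents that add atoms: ozone ([O-][O+]=O)
Why: Ozonolysis cleaves the electron-rich trisubstituted alkene in preference to the vinyl group, and the lactol is oxidized to the lactone; the carbinol centre is untouched.

Step 15
Reactants: 21 (R)-5-ethenyl-5-methyloxolan-2-one
Product: 22 (R)-6-hydroxy-2,6-dimethylocta-1,7-dien-3-one
Conditions: isopropenylmagnesium bromide (1.05 equiv), THF, −78 °C; then H2O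
Reagents that add atoms: isopropenylmagnesium bromide (CC(=C)[Mg]Br)
Why: Grignard mono-addition to the lactone stops at the hemiketal alkoxide at low temperature and gives the hydroxy enone on work-up.

Step 16
Reactants: 22 (R)-6-hydroxy-2,6-dimethylocta-1,7-dien-3-one
Product: 23 (R)-4-hydroxy-2,4-dimethylcyclohex-2-en-1-one
Conditions: second-generation Grubbs catalyst RuCl2(=CHPh)(PCy3)(H2IMes) (3 mol %), CH2Cl2, 40 °C
Reagents that add atoms: none
Why: Ring-closing metathesis of the vinyl carbinol with the 1,1-disubstituted enone alkene gives the six-membered trisubstituted enone.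

**Epoxy iodide 29**

Step 17
Reactants: 24 (S)-3-hydroxyoxolan-2-one
Product: 25 (S)-4-methylpentane-1,3,4-triol
Conditions: MeMgBr (3.5 equiv), THF, 0 → 23 °C; then H2O
Reagents that add atoms: methylmagnesium bromide (C[Mg]Br)
Why: Double Grignard addition to the lactone carbonyl gives the tertiary alcohol without touching the carbinol stereocentre.

Step 18
Reactants: 25 (S)-4-methylpentane-1,3,4-triol
Product: 26 (S)-5-iodo-2-methylpentane-2,3-diol
Conditions: I2, PPh3, imidazole, THF, 0 °C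
Reagents that add atoms: iodine (II)
Why: Appel-type iodination is selective for the primary hydroxyl.

Step 19
Reactants: 26 (S)-5-iodo-2-methylpentane-2,3-diol
Product: 29 (S)-3-(2-iodoethyl)-2,2-dimethyloxirane, via cyclic orthoester 27 (not isolated), via bromo acetate 28 (not isolated)
Conditions: MeC(OMe)3, PPTS (cat.), CH2Cl2, 23 °C; AcBr, 0 °C; then K2CO3, MeOH, 0 °C
Reagents that add atoms: none
Why: Kolb–Sharpless diol-to-epoxide conversion: bromide opens the acetoxonium ion at the tertiary carbon and the freed secondary alkoxide closes the epoxide, so the secondary C–O bond is never broken (retention).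

**Union and endgame**

Step 20
Reactants: 18 2-[Az(OTES)]ethyl iodide; 23 (R)-4-hydroxy-2,4-dimethylcyclohex-2-en-1-one
Product: 33 [(3S,4R)-3-{2-[Az(OTES)]ethyl}-2,4-dimethyl-4-(trimethylsilyloxy)cyclohex-1-en-1-yl]oxy(trimethyl)silane, via Grignard reagent 30 (not isolated), via magnesium alkoxide 31 (not isolated), via magnesium enolate 32 (not isolated)
Conditions: 18: Mg, THF, 40 °C; 23: i-PrMgCl (1.0 equiv), THF, −78 °C; combine, −78 → 0 °C; then TMSCl, Et3N, HMPA, −78 → 23 °C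
Reagents that add atoms: chlorotrimethylsilane (C[Si](C)(C)Cl)
Why: Alkoxide-directed conjugate addition: the magnesium alkoxide delivers the Grignard reagent to the β-carbon on its own face (also the face away from the C4 methyl), setting the new stereocentre cis to the oxygen, and O-silylation traps the enolate regiospecifically.

Step 21
Reactants: 33 bis(trimethylsilyl) enol ether of the conjugate adduct; 29 (S)-3-(2-iodoethyl)-2,2-dimethyloxirane
Product: 35 (2S,3S,4R)-2-{2-[(2S)-3,3-dimethyloxiran-2-yl]ethyl}-3-{2-[Az(OTES)]ethyl}-2,4-dimethyl-4-(trimethylsilyloxy)cyclohexan-1-one, via lithium enolate 34 (not isolated)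
Conditions: MeLi, THF, 0 °C; then 29, HMPA, −40 → 0 °C
Reagents that add atoms: none
Why: MeLi releases the regiodefined lithium enolate, which is alkylated (SN2) anti to the adjacent C3 substituent, setting the quaternary centre with the new chain trans to the linker.

Step 22
Reactants: 35 the alkylated ketone
Product: 36 (1S,2S,3S,4R)-2-{2-[(2S)-3,3-dimethyloxiran-2-yl]ethyl}-3-{2-[Az(OTES)]ethyl}-2,4-dimethyl-4-(trimethylsilyloxy)cyclohexan-1-ol
Conditions: NaBH4, MeOH/THF, 0 °C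
Reagents that add atoms: none
Why: Axial hydride attack, away from the axial methyl on the adjacent quaternary carbon, gives the equatorial alcohol trans to the epoxy-ethyl chain.

Step 23
Reactants: 36 the epoxy alcohol
Product: 38 (3S,5aS,6S,7R,9aS)-6-{2-[(1S,3aS,5R,8aS)-1-hydroxy-1,4,4,6-tetramethyl-1,2,3,3a,4,5,8,8a-octahydroazulen-5-yl]ethyl}-2,2,5a,7-tetramethyldecahydro-1-benzoxepine-3,7-diol, via bis-silyl ether 37 (not isolated)
Conditions: CSA (10 mol %), CH2Cl2, 0 °C; then TBAF, THF, 50 °C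
Reagents that add atoms: none
Why: Acid-catalysed 7-endo epoxide opening at the fully substituted carbon (Markovnikov, SN1-like) closes the trans-fused oxepane with retention at the secondary carbinol, and fluoride then removes both silyl ethers.

**Compound list**

1 | (S)-(−)-limonene | CC1=CC[C@H](CC1)C(C)=C | starting material
2 | (4S)-limonene 1,2-oxide (cis/trans mixture) | CC12OC1C[C@H](CC2)C(C)=C | intermediate
3 | (3S)-6-oxo-3-(prop-1-en-2-yl)heptanal | O=CC[C@H](CCC(C)=O)C(C)=C | intermediate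
4 | (5R)-2-methyl-5-(prop-1-en-2-yl)cyclopent-1-ene-1-carbaldehyde | O=CC1=C(C)CC[C@@H]1C(C)=C | intermediate
5 | [(5R)-2-methyl-5-(prop-1-en-2-yl)cyclopent-1-en-1-yl]methanol | OCC1=C(C)CC[C@@H]1C(C)=C | intermediate
6 | (5R)-1-(bromomethyl)-2-methyl-5-(prop-1-en-2-yl)cyclopent-1-ene | BrCC1=C(C)CC[C@@H]1C(C)=C | intermediate
7 | 3-methyl-1-[(5R)-2-methyl-5-(prop-1-en-2-yl)cyclopent-1-en-1-yl]but-3-en-2-one | C=C(C)C(=O)CC1=C(C)CC[C@@H]1C(C)=C | intermediate
8 | (3aR)-1,4,4,6-tetramethyl-2,3,3a,4,5,6,7,8-octahydroazulen-7-one, C1=C8a alkene, C6 epimers | CC1CC(C)(C)[C@H]2CCC(C)=C2CC1=O | intermediate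
9 | 1,8a-epoxide of 8, oxygen cis to H-3a | CC1CC(C)(C)[C@H]2CC[C@]3(C)O[C@]23CC1=O | intermediate
10 | (1S,3aR)-1-hydroxy-1,4,4,6-tetramethyl-1,2,3,3a,4,5,6,7-octahydroazulen-7-one, C8=C8a alkene, OH cis to H-3a, C6 epimers | CC1CC(C)(C)[C@H]2CC[C@](C)(O)C2=CC1=O | intermediate
11 | (1S,3aS,8aS)-1-hydroxy-1,4,4,6-tetramethyldecahydroazulen-7-one, cis-fused, C6 epimers | CC1CC(C)(C)[C@H]2CC[C@](C)(O)[C@H]2CC1=O | intermediate
12 | (1S,3aS,8aS)-1,4,4,6-tetramethyl-1,7-bis(triethylsilyloxy)-1,2,3,3a,4,5,8,8a-octahydroazulene | CC1=C(O[Si](CC)(CC)CC)C[C@H]2[C@H](CC[C@]2(C)O[Si](CC)(CC)CC)C(C)(C)C1 | intermediate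
13 | (1S,3aS,8aS)-1,4,4,6-tetramethyl-1-(triethylsilyloxy)-1,2,3,3a,4,7,8,8a-octahydroazulen-7-one, C5=C6 alkene | CC1=CC(C)(C)[C@H]2CC[C@](C)(O[Si](CC)(CC)CC)[C@H]2CC1=O | intermediate
14 | (1S,3aS,7R,8aS)-1,4,4,6-tetramethyl-1-(triethylsilyloxy)-1,2,3,3a,4,7,8,8a-octahydroazulen-7-ol | CC1=CC(C)(C)[C@H]2CC[C@](C)(O[Si](CC)(CC)CC)[C@H]2C[C@H]1O | intermediate
15 | 7-O-(1-ethoxyvinyl) ether of 14 (ketene acetal) | CC1=CC(C)(C)[C@H]2CC[C@](C)(O[Si](CC)(CC)CC)[C@H]2C[C@H]1OC(=C)OCC | intermediate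
16 | ethyl 2-[Az(OTES)]acetate | CC1=CC[C@H]2[C@H](CC[C@]2(C)O[Si](CC)(CC)CC)C(C)(C)[C@@H]1CC(=O)OCC | intermediate
17 | 2-[Az(OTES)]ethanol | CC1=CC[C@H]2[C@H](CC[C@]2(C)O[Si](CC)(CC)CC)C(C)(C)[C@@H]1CCO | intermediate
18 | 2-[Az(OTES)]ethyl iodide | CC1=CC[C@H]2[C@H](CC[C@]2(C)O[Si](CC)(CC)CC)C(C)(C)[C@@H]1CCI | intermediate
19 | (R)-(−)-linalool | C=C[C@](C)(O)CCC=C(C)C | starting material
20 | (5R)-5-ethenyl-5-methyloxolan-2-ol (anomers) | C=C[C@]1(C)OC(O)CC1 | intermediate
21 | (R)-5-ethenyl-5-methyloxolan-2-one | C=C[C@]1(C)OC(=O)CC1 | intermediate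
22 | (R)-6-hydroxy-2,6-dimethylocta-1,7-dien-3-one | C=C[C@](C)(O)CCC(=O)C(C)=C | intermediate
23 | (R)-4-hydroxy-2,4-dimethylcyclohex-2-en-1-one | CC1=C[C@](C)(O)CCC1=O | intermediate
24 | (S)-3-hydroxyoxolan-2-one ((S)-α-hydroxy-γ-butyrolactone, from L-malic acid) | O[C@H]1CCOC1=O | starting material
25 | (S)-4-methylpentane-1,3,4-triol | OCC[C@H](O)C(C)(C)O | intermediate
26 | (S)-5-iodo-2-methylpentane-2,3-diol | ICC[C@H](O)C(C)(C)O | intermediate
27 | (5S)-5-(2-iodoethyl)-2-methoxy-2,4,4-trimethyl-1,3-dioxolane | ICC[C@@H]1OC(C)(OC)OC1(C)C | intermediate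
28 | (S)-2-bromo-5-iodo-2-methylpentan-3-yl acetate | ICC[C@H](OC(C)=O)C(C)(C)Br | intermediate
29 | (S)-3-(2-iodoethyl)-2,2-dimethyloxirane | ICC[C@H]1C(C)(C)O1 | intermediate
30 | {2-[Az(OTES)]ethyl}magnesium iodide | CC1=CC[C@H]2[C@H](CC[C@]2(C)O[Si](CC)(CC)CC)C(C)(C)[C@@H]1CC[Mg]I | intermediate
31 | chloromagnesium alkoxide of 23 | CC1=C[C@](C)(O[Mg]Cl)CCC1=O | intermediate
32 | magnesium enolate/alkoxide of the (3S,4R) conjugate adduct | CC1=CC[C@H]2[C@H](CC[C@]2(C)O[Si](CC)(CC)CC)C(C)(C)[C@@H]1CC[C@H]1C(C)=C(O[Mg]I)CC[C@@]1(C)O[Mg]Cl | intermediate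
33 | [(3S,4R)-3-{2-[Az(OTES)]ethyl}-2,4-dimethyl-4-(trimethylsilyloxy)cyclohex-1-en-1-yl]oxy(trimethyl)silane | CC1=CC[C@H]2[C@H](CC[C@]2(C)O[Si](CC)(CC)CC)C(C)(C)[C@@H]1CC[C@H]1C(C)=C(O[Si](C)(C)C)CC[C@@]1(C)O[Si](C)(C)C | intermediate
34 | lithium enolate from 33 | CC1=CC[C@H]2[C@H](CC[C@]2(C)O[Si](CC)(CC)CC)C(C)(C)[C@@H]1CC[C@H]1C(C)=C(O[Li])CC[C@@]1(C)O[Si](C)(C)C | intermediate
35 | (2S,3S,4R)-2-{2-[(2S)-3,3-dimethyloxiran-2-yl]ethyl}-3-{2-[Az(OTES)]ethyl}-2,4-dimethyl-4-(trimethylsilyloxy)cyclohexan-1-one | CC1=CC[C@H]2[C@H](CC[C@]2(C)O[Si](CC)(CC)CC)C(C)(C)[C@@H]1CC[C@H]1[C@](C)(CC[C@H]2C(C)(C)O2)C(=O)CC[C@@]1(C)O[Si](C)(C)C | intermediate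
36 | (1S,2S,3S,4R)-2-{2-[(2S)-3,3-dimethyloxiran-2-yl]ethyl}-3-{2-[Az(OTES)]ethyl}-2,4-dimethyl-4-(trimethylsilyloxy)cyclohexan-1-ol | CC1=CC[C@H]2[C@H](CC[C@]2(C)O[Si](CC)(CC)CC)C(C)(C)[C@@H]1CC[C@H]1[C@](C)(CC[C@H]2C(C)(C)O2)[C@@H](O)CC[C@@]1(C)O[Si](C)(C)C | intermediate
37 | 1-O-triethylsilyl, 7-O-trimethylsilyl bis-ether of 38 (azulene O1, benzoxepine O7) | CC1=CC[C@H]2[C@H](CC[C@]2(C)O[Si](CC)(CC)CC)C(C)(C)[C@@H]1CC[C@H]1[C@]2(C)CC[C@H](O)C(C)(C)O[C@H]2CC[C@@]1(C)O[Si](C)(C)C | intermediate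
38 | (3S,5aS,6S,7R,9aS)-6-{2-[(1S,3aS,5R,8aS)-1-hydroxy-1,4,4,6-tetramethyl-1,2,3,3a,4,5,8,8a-octahydroazulen-5-yl]ethyl}-2,2,5a,7-tetramethyldecahydro-1-benzoxepine-3,7-diol | CC1=CC[C@H]2[C@H](CC[C@]2(C)O)C(C)(C)[C@@H]1CC[C@H]1[C@]2(C)CC[C@H](O)C(C)(C)O[C@H]2CC[C@@]1(C)O | target

**Totals**

Total step count: 23. Longest linear sequence: 17 steps (steps 1–13, then 20–23).

**Three steps most likely to fail, with fallbacks**

Step 6 (7-endo radical cyclization under iron hydride conditions; premature reduction of the tertiary radical may compete). The fallback sets out from 4 and comes back at 11. Intermolecular Fe(acac)3/PhSiH3 coupling of the isopropenyl group of 4 with methyl methacrylate gives the enal ester F1. Alkaline H2O2 (K2CO3, MeOH, 0 °C) epoxidizes the enal anti to the side chain to give the epoxy aldehyde F2. Wharton transposition (N2H4·H2O, AcOH cat., MeOH) gives the tertiary allylic alcohol with an exocyclic methylene F3. LiOH gives the acid F4, and PhSeSePh/PBu3 gives the Se-phenyl selenoester F5. Bu3SnH/AIBN at high dilution then closes the seven-membered ring by 7-endo acyl-radical addition to the exocyclic methylene; the ring-fusion radical takes hydrogen on the hydroxyl face, giving 11 directly and bypassing steps 6–8.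

Step 21 (alkylation of a hindered, fully substituted enolate with an unactivated primary iodide). The fallback sets out from 33 and comes back at 38. Mukaiyama–Michael addition of 33 to acrolein (BF3·OEt2, CH2Cl2, −78 °C) builds the quaternary centre with the same anti sense and gives the keto aldehyde F6. Diphenylsulfonium isopropylide (from isopropyldiphenylsulfonium tetrafluoroborate and t-BuLi, DME, −70 °C) converts the aldehyde into the epoxide F7, as both epimers at the oxirane CH. NaBH4 gives the alcohol F8, CSA gives the oxepane F9, and TBAF gives the triol F10, which is epimeric at benzoxepine C3. Dess–Martin periodinane oxidizes the only secondary alcohol to the 3-ketone F11. NaBH4 then reduces from the less hindered face to the equatorial (3S) alcohol, expected to give 38; this last selectivity is my prediction, not a checked result.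

Step 23 (7-endo against 6-exo epoxide opening). The fallback sets out from 35 and comes back at 38. Aqueous HClO4 in THF hydrolyses the epoxide, and the resulting diol closes onto the ring ketone to give the 6,8-dioxabicyclo[3.2.1]octane ketal F12. DIBAL-H (CH2Cl2, −78 → 0 °C) should coordinate the less hindered ketal oxygen (the one on the secondary carbon), break that C–O bond and deliver hydride with retention. That leaves the oxepane oxygen equatorial and gives the 1-O-triethylsilyl ether F13, with the trans-fused oxepane and free secondary carbinol. TBAF then gives 38.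

Further compounds
F1 | step 6 | methyl 4-[(1R)-2-formyl-3-methylcyclopent-2-en-1-yl]-2,4-dimethylpentanoate (C2 epimers) | O=CC1=C(C)CC[C@@H]1C(C)(C)CC(C)C(=O)OC
F2 | step 6 | 2,3-epoxide of F1 (epoxide trans to the side chain) | O=C[C@]12O[C@@]1(C)CC[C@@H]2C(C)(C)CC(C)C(=O)OC
F3 | step 6 | methyl 4-[(1R,3S)-3-hydroxy-3-methyl-2-methylidenecyclopentyl]-2,4-dimethylpentanoate | C=C1[C@@H](C(C)(C)CC(C)C(=O)OC)CC[C@]1(C)O
F4 | step 6 | 4-[(1R,3S)-3-hydroxy-3-methyl-2-methylidenecyclopentyl]-2,4-dimethylpentanoic acid | C=C1[C@@H](C(C)(C)CC(C)C(O)=O)CC[C@]1(C)O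
F5 | step 6 | Se-phenyl selenoester of F4 | C=C1[C@@H](C(C)(C)CC(C)C(=O)[Se]c2ccccc2)CC[C@]1(C)O
F6 | step 21 | 3-[(1S,2S,3R)-2-{2-[Az(OTES)]ethyl}-1,3-dimethyl-6-oxo-3-(trimethylsilyloxy)cyclohexyl]propanal | CC1=CC[C@H]2[C@H](CC[C@]2(C)O[Si](CC)(CC)CC)C(C)(C)[C@@H]1CC[C@H]1[C@](C)(CCC=O)C(=O)CC[C@@]1(C)O[Si](C)(C)C
F7 | step 21 | 35 as a mixture of epimers at the oxirane CH | CC1=CC[C@H]2[C@H](CC[C@]2(C)O[Si](CC)(CC)CC)C(C)(C)[C@@H]1CC[C@H]1[C@](C)(CCC2OC2(C)C)C(=O)CC[C@@]1(C)O[Si](C)(C)C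
F8 | step 21 | 36 as a mixture of epimers at the oxirane CH | CC1=CC[C@H]2[C@H](CC[C@]2(C)O[Si](CC)(CC)CC)C(C)(C)[C@@H]1CC[C@H]1[C@](C)(CCC2OC2(C)C)[C@@H](O)CC[C@@]1(C)O[Si](C)(C)C
F9 | step 21 | 37 as a mixture of epimers at benzoxepine C3 | CC1=CC[C@H]2[C@H](CC[C@]2(C)O[Si](CC)(CC)CC)C(C)(C)[C@@H]1CC[C@H]1[C@]2(C)CCC(O)C(C)(C)O[C@H]2CC[C@@]1(C)O[Si](C)(C)C
F10 | step 21 | 38 as a mixture of epimers at benzoxepine C3 | CC1=CC[C@H]2[C@H](CC[C@]2(C)O)C(C)(C)[C@@H]1CC[C@H]1[C@]2(C)CCC(O)C(C)(C)O[C@H]2CC[C@@]1(C)O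
F11 | step 21 | 3-oxo analogue of 38 (benzoxepin-3-one) | CC1=CC[C@H]2[C@H](CC[C@]2(C)O)C(C)(C)[C@@H]1CC[C@H]1[C@]2(C)CCC(=O)C(C)(C)O[C@H]2CC[C@@]1(C)O
F12 | step 23 | bicyclic ketal (6,8-dioxabicyclo[3.2.1]octane fused to the cyclohexane; free cyclohexane tertiary alcohol; azulene OTES kept) | CC1=CC[C@H]2[C@H](CC[C@]2(C)O[Si](CC)(CC)CC)C(C)(C)[C@@H]1CC[C@H]1[C@]2(C)CC[C@H]3C(C)(C)O[C@@]2(O3)CC[C@@]1(C)O
F13 | step 23 | 1-O-triethylsilyl ether of 38 (azulene O1) | CC1=CC[C@H]2[C@H](CC[C@]2(C)O[Si](CC)(CC)CC)C(C)(C)[C@@H]1CC[C@H]1[C@]2(C)CC[C@H](O)C(C)(C)O[C@H]2CC[C@@]1(C)O
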